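Over the 15 d of this flask I followed one number: how the ratio of target to side product moves with the partner still in solution.

| flask | starting material | partner | protic impurity | remark | time |
|---|---|---|---|---|---|
| theta | 0.017 M | 2 equiv | 0.011 M | run made earlier |  |
| zeta | 0.017 M | 2 equiv | 0.026 M | run made earlier |  |
| flask | 0.017 M | 2.00 equiv | 0.0170 M |  | 15 d |

- theta (time / d: target / %, side product / %, starting material / %): 1.67: 31.1, 2.7, 2.0; 5.00: 43.2, 4.0, 0; 8.00: 43.8, 3.7, 0; 12.0: 43.5, 4.2, 0.2; 20.0: 43.4, 4.3, 0.1
- zeta (time / d: target / %, side product / %, starting material / %): 4.00: 21.5, 1.7, 0.5; 8.00: 21.6, 1.3, 0.4; 10.0: 21.2, 1.6, 0.2; 15.0: 21.1, 1.8, 0; 20.0: 21.1, 1.8, 0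

(each reading ± 0.3 percentage points)

- the numbers in the tables scatter with a standard deviation of 0.3 percentage points

- ratio of target to side product at 6.0 h
- ratio of target to side product at 15 d
- which of target and side product there is more of at 15 d

I began with the end of the earlier runs. Theta's starting material read 0% at 5.00 d, and its products stayed level from then on, so the plateau readings describe a finished run. There the ratio read 10.7 in theta and 13.0 in zeta. Counting one partner per product, I estimated 0.0259 M of partner left in theta and 0.0301 M in zeta. By this count zeta kept more partner than theta, and it read a higher ratio. I took this to mean that target formation needs partner and side product formation does not.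

So I defined S, the selectivity factor: the ratio of target to side product per unit concentration of partner left, 423 L mol⁻¹ as the mean of the two runs.

Then I ran the flask in my head. In the first hours I took partner as charged, 0.0340 M, which gave a ratio of 14.4 at 6.0 h. Through the middle of the run I expected partner to fall. For the end I interpolated the estimated partner left on the impurity charge between theta and zeta, 0.0276 M, which gave 11.7. That is lower than the early figure, with target ahead.

The forecast gave 11.3 (9 to 14) at 6.0 h and 11.3 (10 to 13) at 15 d, with target ahead: "Both products therefore appear to form in parallel from the starting material, with no interconversion".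

The flask gave 14.3 at 6.0 h and 12.6 at 15 d, with target ahead. Partner stood at 67.6% of its charge at 15.0 d. Divided by S, the end ratio corresponds to 0.0298 M of partner, less than the charge and more than the 0.0230 M left. My estimate of 0.0276 M for this flask stood above that amount left.

    partner + intermediate C ⇌ intermediate D (K = 25.0 L mol⁻¹, k = 120 L mol⁻¹ h⁻¹)
    starting material + partner ⇌ intermediate B (K = 15.0 L mol⁻¹, k = 150 L mol⁻¹ h⁻¹)
    intermediate C → side product (k = 0.0100 h⁻¹)
    partner + intermediate C → target (k = 5.00 L mol⁻¹ h⁻¹)
    starting material + protic impurity → quenched substrate (k = 15.0 L mol⁻¹ h⁻¹)
    starting material + partner → intermediate A (k = 2.80 L mol⁻¹ h⁻¹)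
    intermediate A → intermediate C (k = 0.110 h⁻¹)

In a neighbouring flask with 3.40 equiv of partner, S times the charged partner gives 24.4 at 6.0 h. The computed neighbour gave 25.1.

The earlier runs and the new flask were computed for an exercise.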